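Two things are asked of you: the free [J] at the end of each flask, and how that number moves across the flasks.

    X + Z → J (k1 = 0.130 M⁻¹ s⁻¹)
    2 Z → G (k2 = 0.0116 M⁻¹ s⁻¹)
    E ⇌ J, rate k3*(cs3 - [J]) while solid is left; crystals form when [J] > cs3 (cs3 = 32 mM, k3 = 0.626 s⁻¹)

| flask | X | Z | time |
|---|---|---|---|
| Thursday's | 0.40 M | 0.860 M | 4.0 min |
| Monday's | 0.80 M | 0.860 M | 4.0 min |
| Friday's | 1.5 M | 0.860 M | 4.0 min |

1. [J] (only what is free in solution) at the end for Thursday's, Monday's, Friday's, in this order
2. how that number moves from the first to the last of them (falls all the way / rises, then falls / rises all the way / falls, then rises / hardly changes)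

- J is meant together with its E
- a doubled species enters its step squared and goes two at a time
- solid, in amounts per volume of the solution: E
- the concentration of J that is asked is that of its free form alone
- "hardly changes" means that all values lie within two and a half points (for a concentration: within two and a half percent of the largest)
- run time (Thursday's): 4.0 min

Carry one quantity: 0.208 M⁻¹, the lag factor, the rate constant of making J over the rate constant of crystals taking it up. With crystals standing, free J climbs above the solubility until they remove J as fast as it is made, so the quasi-steady excess of [J] over the solubility is the lag factor times [X][Z].

Take Thursday's in slow motion. At first J is made at 0.0447 M s⁻¹, with Z going to J 2.6 times as fast as to G, so the solubility of 32 mM is passed after 0.716 s. Crystals answer in about 1.60 s, which is shorter than the 6.20 s half-life of X by the first step, so [J] can follow the rule. At the charge the excess reckons to 71.4 mM, more than the solubility, so early [J] is no guide to late [J].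

For the middle I reckon roughly: the Z charge less the X charge is 0.460 M, a starting figure that leaves out the Z the second step takes while X is still going. By hand the second step wears that Z to 0.129 M by the end, and X, decaying on this Z, ends near 0.324 mM. Thursday's excess at the end is therefore 0.00870 mM.

Monday's charges nearly match, but the second step takes Z as well, so I expect Z to end below X. As a rough size only, I set both [X] and [Z] near 0.0321 M, and the excess reckons to 0.213 mM, or 0.666% of the solubility. On Friday's, X stands over Z by 0.640 M, so Z falls pseudo-first-order through about 8.68 decades and the excess drops out of sight. My row is 0.03201 M, 0.03221 M, 32 mM, and the number hardly changes.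

The forecast gives 0.03201 M, 0.03213 M, 0.032 M and hardly changes, holding that “free J sits at the quasi-steady value”. On Monday's the two differ: the forecast has 0.03213 M, my rough figure 0.03221 M.

The simulation gives 0.0320 M, 0.0321 M, 0.0320 M: hardly changes.

Now feed the lag factor the end readings. Thursday's [X] of 0.483 mM and [Z] of 0.113 M give an excess of 0.0113 mM. Monday's [X] of 0.0679 M and [Z] of 0.00935 M give 0.132 mM. The largest single effect in these flasks is how little J dissolves. With that limit taken away, Thursday's [J] at the end is 0.400 M instead of 0.0320 M, and Friday's is 0.809 M.

The constants were drawn at random within sensible limits, and the outcome is calculated.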